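# Proposed synthesis of gnetucleistol F (21) by dearomative arylcarbonylation of a benzofuran

## Analysis of the target

Gnetucleistol F (21) is a 2,3-dihydrobenzofuran (benzene ring A fused to dihydrofuran ring B). It carries a 4-hydroxy-3,5-dimethoxyphenyl group (ring C) on C2, a hydroxymethyl group on C3, a methoxy group on C7, and at C5 an (E)-ethenyl bridge to a resorcinol (ring D). The only stereocentres are C2 (R) and C3 (S); they are adjacent, and the aryl and hydroxymethyl groups are trans on ring B. The (E)-alkene is the only other stereo element. The sensitive parts are the three free phenols and the electron-rich stilbene (air, light), and the benzylic C2–O1 ether. That ether sits para to the ring C phenol and can open through a para-quinone methide once the phenol is free and base is present. The difficulty is to set C2 and C3 in absolute terms on a ring with no other handle for stereocontrol, and to do so without a long linear build-up of ring B. The trans relation is the thermodynamic one as long as C3 carries a carbonyl group, so absolute control at C2 is enough if C3 can be equilibrated afterwards. The strategy rests on the fact that O1, C2, C3, C3a and C7a are the furan ring of a flat 7-methoxybenzofuran. The C2–aryl bond and the C3–CH2OH bond are then the two bonds that a syn carbopalladation of C2=C3 followed by carbonylation would make in one operation.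

## Retrosynthetic reasoning

Numbering used throughout: 1 methyl vanillate, 2 its 5-iodo derivative, 3 ethynyltrimethylsilane, 4 silylalkynylphenol, 5 terminal alkyne (not isolated), 6 benzofuran ester, 7 2,6-dimethoxyphenol, 8 its 4-iodo derivative, 9 silylated aryl iodide, 10 carbon monoxide, 11 cis-diester, 12 trans-diester, 13 diol, 14 aldehyde, 15 3,5-dihydroxybenzaldehyde, 16–19 the resorcinol branch ending in phosphonate 19, 20 tris-silyl ether, 21 target.

**21 from 20.** The three phenols are masked as the same silyl ether, so the last step is one fluoride treatment under buffered conditions. Leaving all phenols protected until the end keeps the C2–O1 bond out of reach of phenoxide-driven opening during every basic step.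

**20 from 14 and 19.** The stilbene C=C bond is cut. This separates the chiral bicyclic part from the achiral resorcinol part, and a Horner–Wadsworth–Emmons reaction of a benzylic phosphonate forms the (E)-alkene reliably. The aldehyde is placed on the bicyclic partner because its C5 carbon is already present from 1. Phosphonate 19 goes back through bromide 18, alcohol 17 and aldehyde 16 to 15 by standard operations.

**14 from 13, and 13 from 12.** Aldehyde 14 comes from diol 13 by oxidation of the benzylic alcohol only; the C3 hydroxymethyl group is not benzylic and is left alone. Diol 13 comes from trans-diester 12 by one hydride reduction of both esters. Carrying both carbons as esters until this point means that no protecting group is needed on either, and the C3 ester is what makes C3 adjustable.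

**12 from 11.** The trans-diester is the C3 epimer of cis-diester 11. Accepting the cis isomer at the key step is the gain here: a syn addition across a ring double bond can only give cis, and the thermodynamic preference then corrects C3 while C2, which has no acidic hydrogen, stays as set.

**11 from 6, 9 and 10.** The C2–C(aryl) bond and the C3–C(carbonyl) bond are cut together. This turns the stereochemical problem into face selection on a planar heteroarene by a chiral palladium catalyst, and makes the route convergent from two simple aromatic pieces. The forward step has to add the aryl group of 9 to C2 of 6, hold palladium on C3 long enough to take up 10, and finish with an alcohol to give the ester.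

**6 from 4 (through 5), 4 from 2 and 3, 2 from 1.** Ring B of the benzofuran is cut at O1–C2 and C3–C3a. That leads to an ortho-alkynylphenol, made by Sonogashira coupling of iodophenol 2 with 3. Iodination of 1 can only go ortho to the phenol, which fixes the 5-ester/7-methoxy pattern of 6.

**9 from 8, and 8 from 7.** The aryl iodide comes from 7 by para-iodination and silylation. The two methoxy groups block both ortho positions, so the iodination has one site.

## Alternatives that were turned down

**Alternative 1:** The O1–C2 bond is cut. The precursor is the diarylpropanol A2, (2S)-2-(5-bromo-2-hydroxy-3-methoxyphenyl)-3-(4-hydroxy-3,5-dimethoxyphenyl)propan-1-ol, which already holds the C3 stereocentre. In the forward step Ag2O (or DDQ) would oxidise the ring C phenol of A2 to its para-quinone methide. The ring A phenol would then add to the methide carbon and close ring B, giving the bromide A1, 4-[(2R,3S)-5-bromo-3-(hydroxymethyl)-7-methoxy-2,3-dihydro-1-benzofuran-2-yl]-2,6-dimethoxyphenol.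
- For it: the reaction type is known and biomimetic, the addition is reversible so the trans isomer should form directly, no epimerisation is needed, and ring C needs no protecting group at that stage.
- Against it: all absolute stereocontrol moves into A2, whose stereocentre carries an aryl, a benzyl and a hydroxymethyl group. That calls for an auxiliary-based alkylation or similar, with several redox and protecting-group steps. C2 is then set only by 1,2-induction from C3. The oxidant must also distinguish the ring C phenol from the ring A phenol. The bromide of A1 still has to be turned into the stilbene by further palladium chemistry in the presence of free phenols.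
- Comparison: each step is more reliable than the key step chosen here, and the trans relation comes without a correction step. The chosen strategy offers instead two skeletal bonds and both stereocentres in one catalytic step from flat achiral parts, and a longest linear sequence of nine steps, which the preparation of A2 alone would nearly use up.

**Alternative 2:** The C3–C3a and O1–C7a bonds are cut. The precursors are the aryl iodide A4, methyl 4-iodo-3-methoxybenzoate, and the cis-epoxide A5, 4-[(2S,3R)-3-(tert-butyldimethylsilyloxymethyl)oxiran-2-yl]-2,6-dimethoxyphenyl pivalate. In the forward step Pd(OAc)2, a phosphine, norbornene and base would effect a Catellani annulation. After oxidative addition and norbornene insertion, the palladacycle formed at the free ortho C–H of A4 would open A5 at the carbon bearing the silyloxymethyl group with inversion. Norbornene extrusion and C–O reductive elimination would then close ring B to give A3, methyl (2R,3S)-2-[3,5-dimethoxy-4-(pivaloyloxy)phenyl]-3-(tert-butyldimethylsilyloxymethyl)-7-methoxy-2,3-dihydro-1-benzofuran-5-carboxylate.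
- For it: both stereocentres come from a preformed epoxide by a stereospecific opening (cis-epoxide to trans product), no epimerisation is needed, and the ortho methoxy group of A4 blocks the second ortho site as this chemistry requires.
- Against it: this annulation is established for terminal epoxides, which are attacked at CH2. A5 would have to be attacked at a secondary carbon next to an electron-rich benzylic C–O bond that is prone to ionise, rearrange or be attacked itself. A5 also needs a Z-alkene and an asymmetric epoxidation of the harder substrate class, about six steps in all. The pivalate must later be removed with base or hydride.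
- Comparison: if its key step worked, the absolute configuration would be sourced more securely than by an untested face selection. Its key step is, however, no less speculative than the chosen one, and its precursor is longer. The chosen strategy offers simpler precursors and a face selection that can be tuned or inverted by the ligand.

**Alternative 3:** The C2–C3 bond is cut. The precursor is the aryl diazoacetate A7, methyl 2-[5-bromo-2-{[4-(tert-butyldimethylsilyloxy)-3,5-dimethoxyphenyl]methoxy}-3-methoxyphenyl]-2-diazoacetate. In the forward step Rh2(S-PTTL)4, dirhodium tetrakis[N-phthaloyl-(S)-tert-leucinate], would generate the carbenoid, which inserts into the benzylic ether C–H bond. This closes ring B as the cis ester A6, methyl (2R,3S)-5-bromo-2-[4-(tert-butyldimethylsilyloxy)-3,5-dimethoxyphenyl]-7-methoxy-2,3-dihydro-1-benzofuran-3-carboxylate.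
- For it: this is the best-precedented enantioselective way to cis-2-aryl-2,3-dihydrobenzofuran-3-carboxylates, and the electron-rich benzylic C–H bond is well suited. A bromine at C5 makes the ring oxygen a poorer leaving group than an ester does, so the later cis-to-trans epimerisation is safer. On both points it is stronger than the chosen route.
- Against it: A7 is built linearly in about six steps and includes a diazo compound. The C5 bromide must then be converted into the stilbene by an extra palladium-catalysed step next to the new stereocentres.
- Comparison: the chosen strategy reaches the same kind of cis ester (11) convergently from 6 and 9 in fewer steps, with the C5 carbon already at a useful oxidation level. The price is an unproven key step, and for that reason the chemistry of this alternative is kept as its fallback.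

Key step: step 6

## Route

Assumption: the sense of induction of the axially chiral bisphosphine in the carbopalladation cannot be derived from structure alone; (R)-SEGPHOS is written for the (2R) series, and its mirror image would be used if the other face turns out to be preferred.

Step 1
Reactants: 1 methyl vanillate (methyl 4-hydroxy-3-methoxybenzoate)
Product: 2 methyl 4-hydroxy-3-iodo-5-methoxybenzoate
Conditions: NIS, CF3CO2H (cat.), MeCN, 0 °C to rt
Reagents that add atoms: N-iodosuccinimide, O=C1CCC(=O)N1I
Why: Electrophilic aromatic iodination; the phenol is the strongest director and its para position is blocked by the ester, so iodine should enter the one free ortho position.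

Step 2
Reactants: 2 methyl 4-hydroxy-3-iodo-5-methoxybenzoate; 3 ethynyltrimethylsilane
Product: 4 methyl 4-hydroxy-3-methoxy-5-[(trimethylsilyl)ethynyl]benzoate
Conditions: PdCl2(PPh3)2 (2 mol %), CuI (4 mol %), Et3N, THF, rt
Reagents that add atoms: none
Why: Sonogashira coupling of an aryl iodide with a terminal alkyne; the free phenol is tolerated at room temperature and the silyl group keeps the second alkyne terminus from coupling.

Step 3
Reactants: 4 methyl 4-hydroxy-3-methoxy-5-[(trimethylsilyl)ethynyl]benzoate
Product: 6 methyl 7-methoxy-1-benzofuran-5-carboxylate, via methyl 3-ethynyl-4-hydroxy-5-methoxybenzoate 5 (not isolated)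
Conditions: Bu4NF, THF, 65 °C
Reagents that add atoms: none
Why: Fluoride removes the alkynyl silyl group, and the phenoxide of 5 then adds to the terminal alkyne in a base-mediated 5-endo-dig hydroalkoxylation, driven by formation of the aromatic furan ring.

Step 4
Reactants: 7 2,6-dimethoxyphenol
Product: 8 4-iodo-2,6-dimethoxyphenol
Conditions: NIS, MeCN, 0 °C
Reagents that add atoms: N-iodosuccinimide, O=C1CCC(=O)N1I
Why: Electrophilic aromatic iodination; both ortho positions of the phenol carry methoxy groups, so the para position is the only strongly activated site.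

Step 5
Reactants: 8 4-iodo-2,6-dimethoxyphenol
Product: 9 tert-butyl(4-iodo-2,6-dimethoxyphenoxy)dimethylsilane
Conditions: TBSCl, imidazole, DMF, rt
Reagents that add atoms: tert-butyldimethylsilyl chloride, CC(C)(C)[Si](C)(C)Cl
Why: Imidazole-promoted silylation of a phenol; the two flanking methoxy groups slow the reaction but also make the resulting aryl silyl ether hindered and robust for the later steps.

Step 6
Reactants: 6 methyl 7-methoxy-1-benzofuran-5-carboxylate; 9 tert-butyl(4-iodo-2,6-dimethoxyphenoxy)dimethylsilane; 10 carbon monoxide
Product: 11 dimethyl (2R,3S)-2-[4-(tert-butyldimethylsilyloxy)-3,5-dimethoxyphenyl]-7-methoxy-2,3-dihydro-1-benzofuran-3,5-dicarboxylate (cis)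
Conditions: Pd(OAc)2 (10 mol %), (R)-SEGPHOS (12 mol %), iPr2NEt (2 equiv), MeOH (10 equiv), CO (1.5 equiv, fed slowly under N2), 6 (3 equiv), 1,4-dioxane, 70 °C
Reagents that add atoms: methanol, CO
Why: Proposed new method: Pd(OAc)2 is reduced in situ to a zerovalent palladium–bisphosphine complex that inserts into the C–I bond of 9; in the hydrogen-bonding medium iodide leaves the arylpalladium, the free site binds C2=C3 of 6, and syn migratory insertion puts the aryl group on C2 (the oxygen-bearing carbon, as in cationic Heck arylation of enol ethers) and palladium on benzylic C3 as a π-benzyl species; the closest known reaction types are intramolecular asymmetric dearomative Heck–carbonylation cascades of indoles and benzofurans and intermolecular Heck-type C2 arylation of benzofurans. No ring is closed; the furan ring of 6 loses its aromaticity and becomes ring B. C2 is set by the enantioface selection of the axially chiral ligand at the insertion, and C3 follows from it because the addition is syn and CO inserts into the C3–palladium bond with retention, so aryl and ester end up cis. The only β-hydrogen, C2–H, lies anti to palladium, so β-hydride elimination is not available and the intermediate can wait for 10; CO insertion and methanolysis of the acylpalladium then release 11 and zerovalent palladium. The step needs carbopalladation to outrun carbonylation of the arylpalladium itself, which is why CO is fed slowly and 6 is used in excess at high concentration. It needs aryl delivery to C2, which the enol-ether polarisation of C2=C3 and the benzylic stabilisation at C3 secure, and it needs CO capture to outrun base-induced loss of C2–H, which a hindered amine base disfavours. Partial epimerisation of 11 at C3 by the amine would be harmless because step 7 does the same.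

Step 7
Reactants: 11 dimethyl (2R,3S)-2-[4-(tert-butyldimethylsilyloxy)-3,5-dimethoxyphenyl]-7-methoxy-2,3-dihydro-1-benzofuran-3,5-dicarboxylate
Product: 12 dimethyl (2R,3R)-2-[4-(tert-butyldimethylsilyloxy)-3,5-dimethoxyphenyl]-7-methoxy-2,3-dihydro-1-benzofuran-3,5-dicarboxylate (trans)
Conditions: DBU (0.3 equiv), toluene, rt
Reagents that add atoms: none
Why: Base-mediated epimerisation through the C3 ester enolate; the trans isomer avoids the eclipsed aryl/ester arrangement and should dominate at equilibrium, C2 has no acidic hydrogen and keeps its configuration, and a non-nucleophilic amidine in an aprotic solvent spares the aryl silyl ether.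

Step 8
Reactants: 12 dimethyl (2R,3R)-2-[4-(tert-butyldimethylsilyloxy)-3,5-dimethoxyphenyl]-7-methoxy-2,3-dihydro-1-benzofuran-3,5-dicarboxylate
Product: 13 [(2R,3S)-2-[4-(tert-butyldimethylsilyloxy)-3,5-dimethoxyphenyl]-7-methoxy-2,3-dihydro-1-benzofuran-3,5-diyl]dimethanol
Conditions: LiAlH4, THF, 0 °C
Reagents that add atoms: none
Why: Hydride reduction of both esters to primary alcohols; no stereocentre is touched (the descriptor at C3 changes only because the substituent priorities change) and the hindered aryl silyl ether should survive at 0 °C.

Step 9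
Reactants: 13 [(2R,3S)-2-[4-(tert-butyldimethylsilyloxy)-3,5-dimethoxyphenyl]-7-methoxy-2,3-dihydro-1-benzofuran-3,5-diyl]dimethanol
Product: 14 (2R,3S)-2-[4-(tert-butyldimethylsilyloxy)-3,5-dimethoxyphenyl]-3-(hydroxymethyl)-7-methoxy-2,3-dihydro-1-benzofuran-5-carbaldehyde
Conditions: MnO2 (activated, excess), CH2Cl2, rt
Reagents that add atoms: none
Why: Chemoselective MnO2 oxidation of the benzylic alcohol at C5; the hydroxymethyl group on C3 is an ordinary primary alcohol and should not react.

Step 10
Reactants: 15 3,5-dihydroxybenzaldehyde
Product: 16 3,5-bis(tert-butyldimethylsilyloxy)benzaldehyde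
Conditions: TBSCl, imidazole, DMF, rt
Reagents that add atoms: tert-butyldimethylsilyl chloride, CC(C)(C)[Si](C)(C)Cl
Why: Standard imidazole-promoted silylation of both phenols.

Step 11
Reactants: 16 3,5-bis(tert-butyldimethylsilyloxy)benzaldehyde
Product: 17 [3,5-bis(tert-butyldimethylsilyloxy)phenyl]methanol
Conditions: NaBH4, MeOH/THF, 0 °C
Reagents that add atoms: none
Why: Borohydride reduction of an aryl aldehyde; short contact at 0 °C keeps the aryl silyl ethers intact.

Step 12
Reactants: 17 [3,5-bis(tert-butyldimethylsilyloxy)phenyl]methanol
Product: 18 [5-(bromomethyl)-1,3-phenylene]bis(oxy)bis(tert-butyldimethylsilane)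
Conditions: CBr4, PPh3, CH2Cl2, 0 °C
Reagents that add atoms: carbon tetrabromide, BrC(Br)(Br)Br
Why: Appel bromination of a benzylic alcohol under neutral conditions that do not touch silyl ethers.

Step 13
Reactants: 18 [5-(bromomethyl)-1,3-phenylene]bis(oxy)bis(tert-butyldimethylsilane)
Product: 19 diethyl [3,5-bis(tert-butyldimethylsilyloxy)benzyl]phosphonate
Conditions: P(OEt)3, neat, 130 °C
Reagents that add atoms: triethyl phosphite, CCOP(OCC)OCC
Why: Michaelis–Arbuzov reaction of a benzylic bromide; bromoethane distils off and drives the reaction.

Step 14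
Reactants: 14 (2R,3S)-2-[4-(tert-butyldimethylsilyloxy)-3,5-dimethoxyphenyl]-3-(hydroxymethyl)-7-methoxy-2,3-dihydro-1-benzofuran-5-carbaldehyde; 19 diethyl [3,5-bis(tert-butyldimethylsilyloxy)benzyl]phosphonate
Product: 20 [(2R,3S)-5-{(E)-2-[3,5-bis(tert-butyldimethylsilyloxy)phenyl]ethenyl}-2-[4-(tert-butyldimethylsilyloxy)-3,5-dimethoxyphenyl]-7-methoxy-2,3-dihydro-1-benzofuran-3-yl]methanol
Conditions: 19 (2.2 equiv), NaN(SiMe3)2 (2.2 equiv), THF, 0 °C, then 14, 0 °C to rt
Reagents that add atoms: none
Why: Horner–Wadsworth–Emmons olefination; the benzylic phosphonate anion adds reversibly to the aldehyde and elimination of phosphate should give the (E)-stilbene, while the extra equivalent of anion covers the free hydroxyl group and the non-nucleophilic amide base spares the aryl silyl ethers.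

Step 15
Reactants: 20 [(2R,3S)-5-{(E)-2-[3,5-bis(tert-butyldimethylsilyloxy)phenyl]ethenyl}-2-[4-(tert-butyldimethylsilyloxy)-3,5-dimethoxyphenyl]-7-methoxy-2,3-dihydro-1-benzofuran-3-yl]methanol
Product: 21 gnetucleistol F, 5-{(E)-2-[(2R,3S)-2-(4-hydroxy-3,5-dimethoxyphenyl)-3-(hydroxymethyl)-7-methoxy-2,3-dihydro-1-benzofuran-5-yl]ethenyl}benzene-1,3-diol
Conditions: Bu4NF (3.3 equiv), AcOH (3.3 equiv), THF, 0 °C to rt, dark, under argon
Reagents that add atoms: none
Why: Fluoride cleavage of three aryl silyl ethers; the acetic acid buffer keeps the liberated phenols protonated, so the ring C phenoxide cannot open the C2–O1 bond through a para-quinone methide, and C2 and C3 are not touched.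

## Compound list

1 | methyl vanillate (methyl 4-hydroxy-3-methoxybenzoate) | COC(=O)c1ccc(O)c(OC)c1 | starting material
2 | methyl 4-hydroxy-3-iodo-5-methoxybenzoate | COC(=O)c1cc(I)c(O)c(OC)c1 | intermediate
3 | ethynyltrimethylsilane | C#C[Si](C)(C)C | starting material
4 | methyl 4-hydroxy-3-methoxy-5-[(trimethylsilyl)ethynyl]benzoate | COC(=O)c1cc(OC)c(O)c(C#C[Si](C)(C)C)c1 | intermediate
5 | methyl 3-ethynyl-4-hydroxy-5-methoxybenzoate | COC(=O)c1cc(OC)c(O)c(C#C)c1 | intermediate
6 | methyl 7-methoxy-1-benzofuran-5-carboxylate | COC(=O)c1cc(OC)c2occc2c1 | intermediate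
7 | 2,6-dimethoxyphenol | COc1cccc(OC)c1O | starting material
8 | 4-iodo-2,6-dimethoxyphenol | COc1cc(I)cc(OC)c1O | intermediate
9 | tert-butyl(4-iodo-2,6-dimethoxyphenoxy)dimethylsilane | COc1cc(I)cc(OC)c1O[Si](C)(C)C(C)(C)C | intermediate
10 | carbon monoxide | [C-]#[O+] | starting material
11 | dimethyl (2R,3S)-2-[4-(tert-butyldimethylsilyloxy)-3,5-dimethoxyphenyl]-7-methoxy-2,3-dihydro-1-benzofuran-3,5-dicarboxylate (cis) | COc1cc([C@@H]2Oc3c(OC)cc(C(=O)OC)cc3[C@@H]2C(=O)OC)cc(OC)c1O[Si](C)(C)C(C)(C)C | intermediate
12 | dimethyl (2R,3R)-2-[4-(tert-butyldimethylsilyloxy)-3,5-dimethoxyphenyl]-7-methoxy-2,3-dihydro-1-benzofuran-3,5-dicarboxylate (trans) | COc1cc([C@@H]2Oc3c(OC)cc(C(=O)OC)cc3[C@H]2C(=O)OC)cc(OC)c1O[Si](C)(C)C(C)(C)C | intermediate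
13 | [(2R,3S)-2-[4-(tert-butyldimethylsilyloxy)-3,5-dimethoxyphenyl]-7-methoxy-2,3-dihydro-1-benzofuran-3,5-diyl]dimethanol | COc1cc([C@@H]2Oc3c(OC)cc(CO)cc3[C@H]2CO)cc(OC)c1O[Si](C)(C)C(C)(C)C | intermediate
14 | (2R,3S)-2-[4-(tert-butyldimethylsilyloxy)-3,5-dimethoxyphenyl]-3-(hydroxymethyl)-7-methoxy-2,3-dihydro-1-benzofuran-5-carbaldehyde | COc1cc([C@@H]2Oc3c(OC)cc(C=O)cc3[C@H]2CO)cc(OC)c1O[Si](C)(C)C(C)(C)C | intermediate
15 | 3,5-dihydroxybenzaldehyde | O=Cc1cc(O)cc(O)c1 | starting material
16 | 3,5-bis(tert-butyldimethylsilyloxy)benzaldehyde | O=Cc1cc(O[Si](C)(C)C(C)(C)C)cc(O[Si](C)(C)C(C)(C)C)c1 | intermediate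
17 | [3,5-bis(tert-butyldimethylsilyloxy)phenyl]methanol | OCc1cc(O[Si](C)(C)C(C)(C)C)cc(O[Si](C)(C)C(C)(C)C)c1 | intermediate
18 | [5-(bromomethyl)-1,3-phenylene]bis(oxy)bis(tert-butyldimethylsilane) | BrCc1cc(O[Si](C)(C)C(C)(C)C)cc(O[Si](C)(C)C(C)(C)C)c1 | intermediate
19 | diethyl [3,5-bis(tert-butyldimethylsilyloxy)benzyl]phosphonate | CCOP(=O)(OCC)Cc1cc(O[Si](C)(C)C(C)(C)C)cc(O[Si](C)(C)C(C)(C)C)c1 | intermediate
20 | [(2R,3S)-5-{(E)-2-[3,5-bis(tert-butyldimethylsilyloxy)phenyl]ethenyl}-2-[4-(tert-butyldimethylsilyloxy)-3,5-dimethoxyphenyl]-7-methoxy-2,3-dihydro-1-benzofuran-3-yl]methanol | COc1cc([C@@H]2Oc3c(OC)cc(/C=C/c4cc(O[Si](C)(C)C(C)(C)C)cc(O[Si](C)(C)C(C)(C)C)c4)cc3[C@H]2CO)cc(OC)c1O[Si](C)(C)C(C)(C)C | intermediate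
21 | gnetucleistol F, 5-{(E)-2-[(2R,3S)-2-(4-hydroxy-3,5-dimethoxyphenyl)-3-(hydroxymethyl)-7-methoxy-2,3-dihydro-1-benzofuran-5-yl]ethenyl}benzene-1,3-diol | COc1cc([C@@H]2Oc3c(OC)cc(/C=C/c4cc(O)cc(O)c4)cc3[C@H]2CO)cc(OC)c1O | target

## Step count and risk

Total: 15 steps. Longest linear sequence: 9 steps (steps 1, 2, 3, 6, 7, 8, 9, 14, 15, from methyl vanillate 1). The branch from 7 has two steps before the key step, and the branch from 15 has four steps before the olefination.

**Step 6 (key step, proposed new method).** Three things are most likely to go wrong.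
- Carbonylation of the arylpalladium before it has added to the benzofuran. CO inserts into an aryl–palladium bond much more readily than a weakly coordinating heteroaromatic C=C bond does, so the aryl iodide may simply be converted into its methyl ester.
- Rearomatisation of the C3–palladium intermediate by loss of C2–H, or opening of ring B by β-oxygen elimination.
- Poor face selection, because this ligand class has no precedent on an intermolecular benzofuran insertion.

Fallback (known chemistry), setting out from 2 and 9 and returning at 11: the C2–C3 bond is closed by a chiral dirhodium carbenoid instead. Iodine–magnesium exchange on 9 (iPrMgCl·LiCl, THF, −20 °C) and quenching with paraformaldehyde should give [4-(tert-butyldimethylsilyloxy)-3,5-dimethoxyphenyl]methanol F1. Mitsunobu etherification of phenol 2 with this alcohol (PPh3, diisopropyl azodicarboxylate, THF) should give methyl 4-{[4-(tert-butyldimethylsilyloxy)-3,5-dimethoxyphenyl]methoxy}-3-iodo-5-methoxybenzoate F2. Palladium-catalysed coupling of the aryl iodide with methyl diazoacetate (Pd(PPh3)4, Et3N, Bu4NBr, MeCN, rt) should give methyl 4-{[4-(tert-butyldimethylsilyloxy)-3,5-dimethoxyphenyl]methoxy}-3-(1-diazo-2-methoxy-2-oxoethyl)-5-methoxybenzoate F3. Rh2(S-PTTL)4, dirhodium tetrakis[N-phthaloyl-(S)-tert-leucinate], in toluene at −78 °C would then effect enantioselective insertion into the benzylic ether C–H bond, a reaction type known to give cis-2-aryl-2,3-dihydrobenzofuran-3-carboxylates, and so deliver 11.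

**Step 7.** The risk is opening of ring B by β-elimination of the ring A phenoxide from the C3 enolate. The ester para to O1 makes that phenoxide a better leaving group, and such an opening would destroy the C2 stereocentre.

Fallback, setting out from 6 and returning at 13: the acceptor on ring A is removed before the key step.
- Reduction of 6 (LiAlH4, THF, 0 °C) gives (7-methoxy-1-benzofuran-5-yl)methanol F4.
- Silylation (TBSCl, imidazole, DMF) gives tert-butyl[(7-methoxy-1-benzofuran-5-yl)methoxy]dimethylsilane F5.
- The conditions of step 6 with 9 and 10 should then give methyl (2R,3S)-2-[4-(tert-butyldimethylsilyloxy)-3,5-dimethoxyphenyl]-5-[(tert-butyldimethylsilyloxy)methyl]-7-methoxy-2,3-dihydro-1-benzofuran-3-carboxylate F6.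
- Epimerisation with DBU now has no para acceptor to assist ring opening and gives the (2R,3R) trans ester, methyl (2R,3R)-2-[4-(tert-butyldimethylsilyloxy)-3,5-dimethoxyphenyl]-5-[(tert-butyldimethylsilyloxy)methyl]-7-methoxy-2,3-dihydro-1-benzofuran-3-carboxylate F7.
- LiAlH4 reduction gives [(2R,3S)-2-[4-(tert-butyldimethylsilyloxy)-3,5-dimethoxyphenyl]-5-[(tert-butyldimethylsilyloxy)methyl]-7-methoxy-2,3-dihydro-1-benzofuran-3-yl]methanol F8.
- Mild acid (pyridinium p-toluenesulfonate, MeOH, rt) removes the primary alkyl silyl ether in preference to the hindered aryl one and gives 13.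

**Step 14.** The risk is transfer of the unhindered phenolic silyl groups of the phosphonate to the C3 alkoxide or their loss to base. This would leave phenoxide-bearing anions of low reactivity and stall the olefination. Loss of the ring C silyl group would expose C2–O1 to opening.

Fallback, setting out from 14 and 16 and returning at 20: the alkene is made by cross-metathesis instead.
- Wittig methylenation of 14 (Ph3PCH3Br, NaN(SiMe3)2, THF, 0 °C) gives [(2R,3S)-2-[4-(tert-butyldimethylsilyloxy)-3,5-dimethoxyphenyl]-5-ethenyl-7-methoxy-2,3-dihydro-1-benzofuran-3-yl]methanol F9.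
- The same methylenation of 16 gives [(5-ethenyl-1,3-phenylene)bis(oxy)]bis(tert-butyldimethylsilane) F10.
- Cross-metathesis of the two styrenes with the second-generation Hoveyda–Grubbs catalyst (CH2Cl2, 40 °C, excess of the resorcinol styrene) should give the (E)-stilbene 20; the free alcohol is tolerated.

**Step 3.** The risk is incomplete ring closure of the terminal alkyne 5 after desilylation, since the phenoxide is deactivated by the para ester, together with partial ester hydrolysis by wet fluoride.

Fallback, setting out from 4 and returning at 6: the ring is closed before the silyl group is removed. Heating 4 under metal catalysis (PdCl2(PPh3)2, CuI, Et3N, DMF, 70 °C) should give methyl 7-methoxy-2-(trimethylsilyl)-1-benzofuran-5-carboxylate F11 by metal-activated 5-endo-dig attack of the phenol. Protodesilylation at C2 (Bu4NF, THF, rt) then gives 6.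

## Further compounds

F1 | step 6 | [4-(tert-butyldimethylsilyloxy)-3,5-dimethoxyphenyl]methanol | COc1cc(CO)cc(OC)c1O[Si](C)(C)C(C)(C)C
F2 | step 6 | methyl 4-{[4-(tert-butyldimethylsilyloxy)-3,5-dimethoxyphenyl]methoxy}-3-iodo-5-methoxybenzoate | COC(=O)c1cc(I)c(OCc2cc(OC)c(O[Si](C)(C)C(C)(C)C)c(OC)c2)c(OC)c1
F3 | step 6 | methyl 4-{[4-(tert-butyldimethylsilyloxy)-3,5-dimethoxyphenyl]methoxy}-3-(1-diazo-2-methoxy-2-oxoethyl)-5-methoxybenzoate | COC(=O)C(=[N+]=[N-])c1cc(C(=O)OC)cc(OC)c1OCc1cc(OC)c(O[Si](C)(C)C(C)(C)C)c(OC)c1
F4 | step 7 | (7-methoxy-1-benzofuran-5-yl)methanol | COc1cc(CO)cc2ccoc12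
F5 | step 7 | tert-butyl[(7-methoxy-1-benzofuran-5-yl)methoxy]dimethylsilane | COc1cc(CO[Si](C)(C)C(C)(C)C)cc2ccoc12
F6 | step 7 | methyl (2R,3S)-2-[4-(tert-butyldimethylsilyloxy)-3,5-dimethoxyphenyl]-5-[(tert-butyldimethylsilyloxy)methyl]-7-methoxy-2,3-dihydro-1-benzofuran-3-carboxylate (cis) | COc1cc([C@@H]2Oc3c(OC)cc(CO[Si](C)(C)C(C)(C)C)cc3[C@@H]2C(=O)OC)cc(OC)c1O[Si](C)(C)C(C)(C)C
F7 | step 7 | methyl (2R,3R)-2-[4-(tert-butyldimethylsilyloxy)-3,5-dimethoxyphenyl]-5-[(tert-butyldimethylsilyloxy)methyl]-7-methoxy-2,3-dihydro-1-benzofuran-3-carboxylate (trans) | COc1cc([C@@H]2Oc3c(OC)cc(CO[Si](C)(C)C(C)(C)C)cc3[C@H]2C(=O)OC)cc(OC)c1O[Si](C)(C)C(C)(C)C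
F8 | step 7 | [(2R,3S)-2-[4-(tert-butyldimethylsilyloxy)-3,5-dimethoxyphenyl]-5-[(tert-butyldimethylsilyloxy)methyl]-7-methoxy-2,3-dihydro-1-benzofuran-3-yl]methanol | COc1cc([C@@H]2Oc3c(OC)cc(CO[Si](C)(C)C(C)(C)C)cc3[C@H]2CO)cc(OC)c1O[Si](C)(C)C(C)(C)C
F9 | step 14 | [(2R,3S)-2-[4-(tert-butyldimethylsilyloxy)-3,5-dimethoxyphenyl]-5-ethenyl-7-methoxy-2,3-dihydro-1-benzofuran-3-yl]methanol | COc1cc([C@@H]2Oc3c(OC)cc(C=C)cc3[C@H]2CO)cc(OC)c1O[Si](C)(C)C(C)(C)C
F10 | step 14 | [(5-ethenyl-1,3-phenylene)bis(oxy)]bis(tert-butyldimethylsilane) | C=Cc1cc(O[Si](C)(C)C(C)(C)C)cc(O[Si](C)(C)C(C)(C)C)c1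
F11 | step 3 | methyl 7-methoxy-2-(trimethylsilyl)-1-benzofuran-5-carboxylate | COC(=O)c1cc(OC)c2oc([Si](C)(C)C)cc2c1
A1 | alternative 1 | 4-[(2R,3S)-5-bromo-3-(hydroxymethyl)-7-methoxy-2,3-dihydro-1-benzofuran-2-yl]-2,6-dimethoxyphenol | COc1cc([C@@H]2Oc3c(OC)cc(Br)cc3[C@H]2CO)cc(OC)c1O
A2 | alternative 1 | (2S)-2-(5-bromo-2-hydroxy-3-methoxyphenyl)-3-(4-hydroxy-3,5-dimethoxyphenyl)propan-1-ol | COc1cc(C[C@H](CO)c2cc(Br)cc(OC)c2O)cc(OC)c1O
A3 | alternative 2 | methyl (2R,3S)-2-[3,5-dimethoxy-4-(pivaloyloxy)phenyl]-3-(tert-butyldimethylsilyloxymethyl)-7-methoxy-2,3-dihydro-1-benzofuran-5-carboxylate | COc1cc([C@@H]2Oc3c(OC)cc(C(=O)OC)cc3[C@H]2CO[Si](C)(C)C(C)(C)C)cc(OC)c1OC(=O)C(C)(C)C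
A4 | alternative 2 | methyl 4-iodo-3-methoxybenzoate | COC(=O)c1ccc(I)c(OC)c1
A5 | alternative 2 | 4-[(2S,3R)-3-(tert-butyldimethylsilyloxymethyl)oxiran-2-yl]-2,6-dimethoxyphenyl pivalate (cis-epoxide) | COc1cc([C@@H]2O[C@@H]2CO[Si](C)(C)C(C)(C)C)cc(OC)c1OC(=O)C(C)(C)C
A6 | alternative 3 | methyl (2R,3S)-5-bromo-2-[4-(tert-butyldimethylsilyloxy)-3,5-dimethoxyphenyl]-7-methoxy-2,3-dihydro-1-benzofuran-3-carboxylate (cis) | COc1cc([C@@H]2Oc3c(OC)cc(Br)cc3[C@@H]2C(=O)OC)cc(OC)c1O[Si](C)(C)C(C)(C)C
A7 | alternative 3 | methyl 2-[5-bromo-2-{[4-(tert-butyldimethylsilyloxy)-3,5-dimethoxyphenyl]methoxy}-3-methoxyphenyl]-2-diazoacetate | COC(=O)C(=[N+]=[N-])c1cc(Br)cc(OC)c1OCc1cc(OC)c(O[Si](C)(C)C(C)(C)C)c(OC)c1
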